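Age counts.

the same everywhere: free catalyst 1.2 mM

| charge | starting material | partner | remark | time |
|---|---|---|---|---|
| zeta | 25 mM | 30 mM | run made earlier |  |
| epsilon | 12 mM | 30 mM | run made earlier |  |
| cedar | 25 mM | 30.0 mM (fed, over 1.60 d) | a stirred flask in which partner is dosed at a steady rate over 1.60 d without added volume, worked up at 2.0 d | 2.0 d |
| ash | 25 mM (fed, over 1.60 d) | 30.0 mM | all but starting material at the start; starting material goes in evenly over 1.60 d, the run ends at 2.0 d | 2.0 d |
| larch | 25 mM | 30.0 mM | everything together in a closed stirred flask, run for 2.0 d | 2.0 d |
| maple | 25 mM | 30.0 mM | one stirred flow tank at steady state, fed with the mixture as stated, mean residence time 2.0 d |  |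

| run | time / h | target / % | starting material / % |
|---|---|---|---|
| zeta | 2.50 | 0.3 | 90.8 |
| zeta | 8.00 | 2.5 | 76.1 |
| zeta | 15.0 | 6.9 | 64.4 |
| zeta | 20.0 | 9.3 | 58.4 |
| zeta | 30.0 | 15.3 | 50.9 |
| zeta | 40.0 | 21.2 | 44.3 |
| zeta | 50.0 | 25.9 | 39.8 |
| epsilon | 0.500 | 0.1 | 97.7 |
| epsilon | 1.33 | 0 | 94.7 |
| epsilon | 2.50 | 0.2 | 90.8 |
| epsilon | 4.00 | 1.0 | 85.5 |
| epsilon | 6.00 | 1.4 | 80.5 |
| epsilon | 8.00 | 2.7 | 75.5 |
| epsilon | 10.0 | 3.3 | 71.6 |

(standard deviation of a reading: 0.3 percentage points)

1. the set-up with the highest amount of target at the outlet or at the end, in percent of the starting material put in ("none" if the first two lie within 2 percentage points) (cedar / ash / larch / maple / none)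
2. amount of target at the outlet or at the end, in percent of the starting material put in, cedar
3. amount of target at the outlet or at the end, in percent of the starting material put in, ash
4. amount of target at the outlet or at the end, in percent of the starting material put in, larch
5. amount of target at the outlet or at the end, in percent of the starting material put in, maple

- the stated concentrations are those of everything mixed, before any reaction; amounts are the same in each set-up
- the feed brings no volume worth counting
- the earlier runs were made in a closed, stirred flask

Zeta is charged with twice the starting material of epsilon, yet at 8.00 h zeta keeps 76.1% of it and epsilon 75.5%, with target at 2.5% and 2.7%. So in these runs the percent curve does not follow the charge, as for a pseudo-first-order loss, and a portion of starting material can be reckoned to run along the zeta curve from the moment it enters.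

Ash then has two extremes. With its starting material present from the start, each portion is 48 h old at the end, and zeta read at that age gives 25.0%. With the feed entering at once as dosing ends, each portion is 9.60 h old, and zeta gives 3.51%. The even feed lies between these, and the zeta target curve is close to straight over those ages, so one age can stand for the whole feed. The end time less half the dosing time, 28.8 h, is the mean age of the fed starting material. Zeta at that age gives my own figure for ash, 14.6%. Larch, with the charges of zeta, is the older extreme. Cedar's partner arrives late, and both runs held partner at 30 mM, so mean age gives no figure for cedar.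

The forecast names larch, with cedar 21.5%, ash 15%, larch 25% and maple 22.5%; for ash its ground is that “late-fed material has too little time”.

    target ⇌ isomer of the product (K = 0.830, k = 1.80 × 10⁻⁴ /min)
    starting material + free catalyst ⇌ free catalyst + open intermediate (K = 1.00, k = 0.590 /M/min)
    partner + catalyst intermediate → free catalyst + target (k = 0.560 /M/min)
    free catalyst + open intermediate ⇌ catalyst intermediate (K = 70.0 /M, k = 0.650 /M/min)

Ash gives 15.1%, against 14.6% read at mean age 28.8 h, and larch leads with 24.8%, ahead of cedar at 21.1% and maple at 19.4%. The forecast stands, but larch's figure has moved by 5 points with free catalyst lowered to 0.962 mM. The neighbour flask, ash read at 5.0 d, has a mean age of 4.20 d. The zeta slope between its last two readings, continued to that age, gives 49.8%, and that flask holds 39.2% target beside 16.7% isomer of the product.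

The earlier runs and the new flask were computed from invented constants, noise included.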